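The C40 polyene has a C2 axis through the central C15=C15' double bond, so it is cut there into two identical (6S)-α-retinal units. Their reductive carbonyl–carbonyl coupling creates that double bond and doubles the skeleton in one operation, leaving the two 2,6,6-trimethylcyclohex-2-enyl rings untouched. The coupling partner is a C20 tetraenal whose ring carries the C4=C5 alkene and the allylic C6–H stereocenter. It is made from all-trans-retinoic acid: the β ring is oxidized at C4, the ketone is reduced enantioselectively, and a stereospecific reductive 1,3-transposition moves the alkene from C5=C6 to C4=C5 while transferring the C4 configuration to C6.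

Key step: step 7

Remark: retinoid/carotenoid numbering is used (ring C1 = gem-dimethyl carbon, C4 = ring CH2 next to the methyl-bearing C5, C6 = ring carbon bearing the chain, chain C7 to C15), and all operations are assumed to be run under argon in dim light.

Step 1
Reactants: 1 all-trans-retinoic acid
Product: 2 methyl all-trans-retinoate
Conditions: MeI, K2CO3, DMF, rt, dark
Reagents that add atoms: iodomethane, CI
Why: Carboxylate O-alkylation (SN2 esterification) under a mild base should leave the polyene geometry untouched and masks the acid for the oxidation and hydride steps that follow.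

Step 2
Reactants: 2 methyl all-trans-retinoate
Product: 3 methyl all-trans-4-oxoretinoate
Conditions: activated MnO2 (large excess), CH2Cl2, rt, dark
Reagents that add atoms: manganese dioxide, O=[Mn]=O
Why: Allylic C–H oxidation: the ring C4 methylene is the only CH2 allylic to the electron-rich tetrasubstituted C5=C6 end of the polyene, and MnO2 is known to oxidize retinoate esters to the ring enone at this position while sparing the ester-terminated chain.

Step 3
Reactants: 3 methyl all-trans-4-oxoretinoate
Product: 4 methyl (4R)-4-hydroxyretinoate
Conditions: (S)-1-methyl-3,3-diphenyltetrahydro-1H,3H-pyrrolo[1,2-c][1,3,2]oxazaborole ((S)-Me-CBS, cat.), catecholborane, toluene, -78 °C; then MeOH, aq. NaHCO3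
Reagents that add atoms: none
Why: Corey–Bakshi–Shibata reduction: the ketone should bind the catalyst boron anti to its larger substituent, the methyl-bearing C5 alkenyl carbon, so that hydride from the nitrogen-bound borane adds to the face that gives 4R, while the ester is inert to catecholborane at this temperature.

Step 4
Reactants: 4 methyl (4R)-4-hydroxyretinoate; 5 2-nitrobenzenesulfonylhydrazide (NBSH)
Product: 8 methyl (6S)-α-retinoate, via N-sulfonylhydrazine adduct 6 (not isolated), via allylic diazene 7 (not isolated)
Conditions: PPh3, diethyl azodicarboxylate, N-methylmorpholine, -30 °C, then 23 °C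
Reagents that add atoms: none
Why: Mitsunobu reaction followed by allylic diazene retro-ene rearrangement (reductive 1,3-transposition): the sulfonamide nitrogen of 5 displaces the C4 oxygen with inversion to give 6, which on warming loses 2-nitrobenzenesulfinic acid to the (4S)-diazene 7, and the concerted loss of N2 from 7 places H on C6 on the face that carried nitrogen and moves the alkene to C4=C5, so that 4R in 4 should become 6S in 8.

Step 5
Reactants: 8 methyl (6S)-α-retinoate
Product: 9 (6S)-α-retinol
Conditions: i-Bu2AlH, CH2Cl2, -78 °C; aq. potassium sodium tartrate work-up
Reagents that add atoms: none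
Why: Aluminium hydride 1,2-reduction of the conjugated ester to the primary allylic alcohol is non-basic at low temperature, so the vinylogously acidic C6–H and the isolated C4=C5 alkene should be untouched.

Step 6
Reactants: 9 (6S)-α-retinol
Product: 10 (6S)-α-retinal
Conditions: activated MnO2, CH2Cl2, rt, dark, no base
Reagents that add atoms: none
Why: Heterogeneous MnO2 oxidation is selective for the polyenylic primary alcohol and runs under neutral conditions, so no dienolate toward C6 should form and the C4=C5 alkene should not move into conjugation.

Step 7
Reactants: 10 (6S)-α-retinal (two molecules)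
Product: 12 (6S,6'S)-ε-carotene, via titanium 15,15'-pinacolate 11 (not isolated)
Conditions: TiCl3(DME)1.5, Zn-Cu couple, DME, reflux; then 10, reflux; filtration; heptane, reflux; crystallization
Reagents that add atoms: none
Why: McMurry carbonyl olefination: zerovalent titanium, made from TiCl3(DME)1.5 and the Zn-Cu couple, transfers single electrons to two molecules of 10 to give delocalized ketyl radicals that join at C15 and C15' on the metal to the pinacolate 11, whose two C–O bonds are then cleaved at reflux to leave the C15=C15' double bond. The closest known reaction is the reductive homocoupling of all-trans-retinal to β-carotene with low-valent titanium, from which 10 differs only in the position of the remote ring alkene. No ring is closed; the only bond made is C15–C15', and because of the C2 axis one aldehyde serves as both partners, so no cross-coupling selectivity is needed. No stereocenter is created: C6 and C6' are carried in from 10, and the medium holds neither base nor protic acid that could remove the vinylogously acidic C6–H or shift the C4=C5 alkene. The selectivity required is E geometry at C15=C15', which the stepwise deoxygenation of the conjugated pinacolate should favour and which brief heating in heptane should complete, since a central cis bond in a carotene is thermally labile. Because two molecules of 10 are joined, most of any minor 6R material should end up in the meso (6R,6'S) diastereomer and be removed on crystallization.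

Compound list
1 | all-trans-retinoic acid | CC1=C(/C=C/C(C)=C/C=C/C(C)=C/C(=O)O)C(C)(C)CCC1 | starting material
2 | methyl all-trans-retinoate | COC(=O)/C=C(C)/C=C/C=C(C)/C=C/C1=C(C)CCCC1(C)C | intermediate
3 | methyl all-trans-4-oxoretinoate | COC(=O)/C=C(C)/C=C/C=C(C)/C=C/C1=C(C)C(=O)CCC1(C)C | intermediate
4 | methyl (4R)-4-hydroxyretinoate | COC(=O)/C=C(C)/C=C/C=C(C)/C=C/C1=C(C)[C@H](O)CCC1(C)C | intermediate
5 | 2-nitrobenzenesulfonylhydrazide (NBSH) | NNS(=O)(=O)c1ccccc1[N+](=O)[O-] | starting material
6 | methyl (4S)-4-[1-(2-nitrophenylsulfonyl)hydrazinyl]retinoate (Mitsunobu adduct, not isolated) | COC(=O)/C=C(C)/C=C/C=C(C)/C=C/C1=C(C)[C@@H](N(N)S(=O)(=O)c2ccccc2[N+](=O)[O-])CCC1(C)C | intermediate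
7 | methyl (4S)-4-diazenylretinoate (allylic monoalkyl diazene, not isolated) | COC(=O)/C=C(C)/C=C/C=C(C)/C=C/C1=C(C)[C@@H](N=N)CCC1(C)C | intermediate
8 | methyl (6S)-α-retinoate, methyl (2E,4E,6E,8E)-3,7-dimethyl-9-[(1S)-2,6,6-trimethylcyclohex-2-en-1-yl]nona-2,4,6,8-tetraenoate | COC(=O)/C=C(C)/C=C/C=C(C)/C=C/[C@@H]1C(C)=CCCC1(C)C | intermediate
9 | (6S)-α-retinol | OC/C=C(C)/C=C/C=C(C)/C=C/[C@@H]1C(C)=CCCC1(C)C | intermediate
10 | (6S)-α-retinal | O=C/C=C(C)/C=C/C=C(C)/C=C/[C@@H]1C(C)=CCCC1(C)C | intermediate
11 | titanium-bound 15,15'-pinacolate from two molecules of 10 (not isolated; drawn as the dialkoxide with titanium omitted, C15 and C15' configuration not defined) | [O-]C(/C=C(C)/C=C/C=C(C)/C=C/[C@@H]1C(C)=CCCC1(C)C)C([O-])/C=C(C)/C=C/C=C(C)/C=C/[C@@H]1C(C)=CCCC1(C)C | intermediate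
12 | (6S,6'S)-ε-carotene | CC1=CCCC(C)(C)[C@@H]1/C=C/C(C)=C/C=C/C(C)=C/C=C/C=C(C)/C=C/C=C(C)/C=C/[C@@H]1C(C)=CCCC1(C)C | target

Total step count: 7
Longest linear sequence: 7 steps (1 to 12)

Steps most likely to fail

Step 4. The activated C4 oxygen may leave by ionization or elimination before the sulfonylhydrazide attacks, which would erode the C4 configuration or dehydrate the ring. The displacement at the hindered C4 may also be too slow at the temperature the reagent tolerates. The fallback sets out from 4 and comes back at 8. Compound 4 is formylated with acetic formic anhydride and pyridine in CH2Cl2 at 0 °C to methyl (4R)-4-(formyloxy)retinoate F1. F1 is then treated with Pd(OAc)2 and n-Bu3P in THF at room temperature. Zerovalent palladium formed in the flask should ionize the formate with inversion to a π-allyl complex over C4–C5–C6. Loss of CO2 gives a palladium hydride, and reductive elimination should place H on the more substituted terminus C6 from the metal-bearing face, anti to the original C4–O bond. This is the same 4R to 6S outcome as in step 4, reached without a Mitsunobu reaction.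

Step 3. Hydride delivery may show poor facial selectivity, because the ketone lies between two ring carbons of similar bulk, or conjugate reduction of the extended enone may compete. The fallback sets out from 3 and comes back at 4. Luche reduction (NaBH4, CeCl3·7H2O, MeOH, 0 °C) gives methyl rac-4-hydroxyretinoate F2. F2 is resolved by lipase-catalysed acylation (immobilized Candida antarctica lipase B, vinyl acetate, t-BuOMe, 30 °C). By the usual empirical rule for secondary alcohols this should acylate the 4R enantiomer faster, giving methyl (4R)-4-acetoxyretinoate F3 and leaving methyl (4S)-4-hydroxyretinoate F4. After chromatographic separation, methanolysis of F3 (K2CO3, MeOH, 0 °C) gives 4. F4 is returned to 3 with MnO2 and recycled.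

Step 7. The coupling may stall at the pinacol stage, or the polyene may be over-reduced or scrambled in geometry on the titanium surface. The fallback sets out from 9 and 10 and comes back at 12, forming the same C15=C15' bond. Compound 9 is converted with PPh3·HBr in MeOH at room temperature into (6S)-α-retinyltriphenylphosphonium bromide F5. Wittig olefination of F5 with 10 in EtOH and 1,2-epoxybutane at reflux uses the epoxide as the HBr acceptor, so no strong base is present. Thermal equilibration of the central double bond in heptane and crystallization should then give 12.

Further compounds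
F1 | step 4 | methyl (4R)-4-(formyloxy)retinoate | COC(=O)/C=C(C)/C=C/C=C(C)/C=C/C1=C(C)[C@H](OC=O)CCC1(C)C
F2 | step 3 | methyl rac-4-hydroxyretinoate | COC(=O)/C=C(C)/C=C/C=C(C)/C=C/C1=C(C)C(O)CCC1(C)C
F3 | step 3 | methyl (4R)-4-acetoxyretinoate | COC(=O)/C=C(C)/C=C/C=C(C)/C=C/C1=C(C)[C@H](OC(C)=O)CCC1(C)C
F4 | step 3 | methyl (4S)-4-hydroxyretinoate | COC(=O)/C=C(C)/C=C/C=C(C)/C=C/C1=C(C)[C@@H](O)CCC1(C)C
F5 | step 7 | (6S)-α-retinyltriphenylphosphonium bromide | [Br-].c1ccccc1[P+](c1ccccc1)(c1ccccc1)C/C=C(C)/C=C/C=C(C)/C=C/[C@@H]1C(C)=CCCC1(C)C
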